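**Retrosynthetic overview**
- The target is a (3R)-3-dienyl-8-hydroxyisochroman-1-one. The route rests on one feature: lactone carbonyl C1 of ring B lies between O2 and C8a, and C8a is the ring A carbon flanked by C8 (phenol oxygen) and C4a (the C4 arm). A bromine at C8a and a methyl carbonate on the C3 oxygen therefore mark both ends of the C8a–C1 bond.
- Key disconnection C8a–C1: bromine–lithium exchange and intramolecular acyl transfer from the carbonate close ring B, the only ring formed; ring A comes from the starting benzaldehyde.
- The carbonate comes from the (R)-dienol. Its stereocentre (C3 of the target) is set by oxazaborolidine reduction of the dienone, and the carbinol–diene bond by Nozaki–Hiyama–Kishi coupling of an arylacetaldehyde with a (1E,3E)-dienyl iodide.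
- The arylacetaldehyde comes from 2-bromo-3-hydroxybenzaldehyde (methoxymethyl ether, one-carbon Wittig homologation); the dienyl iodide from tetradecanal (formyl Wittig, Takai olefination).
- The methoxymethyl group is removed last.

Key step: step 10

Assumption: in the oxazaborolidine reduction of ketone 15 the conjugated dienyl group is taken to act as the larger carbonyl substituent, as it does in simple alkenyl alkyl ketones.

**Route**

Step 1
Reactants: 1 tetradecanal; 2 (triphenylphosphoranylidene)acetaldehyde
Product: 3 (E)-hexadec-2-enal
Conditions: 2 (1.0 equiv), toluene, 80 °C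
Reagents that add atoms: (triphenylphosphoranylidene)acetaldehyde 2, O=CC=P(c1ccccc1)(c1ccccc1)c1ccccc1
Why: Wittig olefination with the stabilized formyl ylide is E-selective and should stop largely at the mono-homologated enal when the ylide is limiting, because the conjugated product aldehyde is less electrophilic than tetradecanal.

Step 2
Reactants: 3 (E)-hexadec-2-enal; 4 iodoform
Product: 5 (1E,3E)-1-iodoheptadeca-1,3-diene
Conditions: CrCl2 (6 equiv), CHI3 (2 equiv), THF, 0 °C → rt, dark
Reagents that add atoms: iodoform 4, IC(I)I
Why: Takai olefination, in which the geminal dichromium species formed from CHI3 and CrCl2 adds to the aldehyde and eliminates to the (E)-alkenyl iodide while the existing E double bond is not touched.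

Step 3
Reactants: 6 2-bromo-3-hydroxybenzaldehyde; 7 chloromethyl methyl ether
Product: 8 2-bromo-3-(methoxymethoxy)benzaldehyde
Conditions: MOMCl (1.5 equiv), i-Pr2NEt (2 equiv), CH2Cl2, 0 °C → rt
Reagents that add atoms: chloromethyl methyl ether 7, COCCl
Why: Williamson-type O-alkylation of the phenol with the reactive α-chloro ether masks it as a base-stable acetal that later also helps to hold the aryllithium.

Step 4
Reactants: 8 2-bromo-3-(methoxymethoxy)benzaldehyde; 9 (methoxymethyl)triphenylphosphonium chloride
Product: 10 2-bromo-1-(2-methoxyethenyl)-3-(methoxymethoxy)benzene (E/Z mixture)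
Conditions: 9 (1.3 equiv), KOtBu (1.25 equiv), THF, 0 °C; then 8, 0 °C → rt
Reagents that add atoms: (methoxymethyl)triphenylphosphonium chloride 9, [Cl-].COC[P+](c1ccccc1)(c1ccccc1)c1ccccc1
Why: Wittig olefination with the non-stabilized methoxymethylene ylide gives the one-carbon homologated enol ether, and its E/Z ratio is of no consequence because both isomers lead to the same aldehyde.

Step 5
Reactants: 10 2-bromo-1-(2-methoxyethenyl)-3-(methoxymethoxy)benzene
Product: 12 2-[2-bromo-3-(methoxymethoxy)phenyl]acetaldehyde, via acetoxymercurio aldehyde 11 (not isolated)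
Conditions: Hg(OAc)2 (1.2 equiv), THF/H2O (10:1), 0 °C; then sat. aq. KI; product used at once
Reagents that add atoms: water, O
Why: Mercury-assisted enol ether hydrolysis, in which oxymercuration of the electron-rich enol ether and iodide-induced demercuration of the α-mercurio aldehyde free the arylacetaldehyde near neutral pH, so the acid-labile aryl methoxymethyl acetal should survive.

Step 6
Reactants: 12 2-[2-bromo-3-(methoxymethoxy)phenyl]acetaldehyde; 5 (1E,3E)-1-iodoheptadeca-1,3-diene
Product: 14 rac-(3E,5E)-1-[2-bromo-3-(methoxymethoxy)phenyl]nonadeca-3,5-dien-2-ol, via dienylchromium dichloride 13 (not isolated)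
Conditions: 5 (1.5 equiv), CrCl2 (4 equiv), NiCl2 (1 mol%), DMSO, rt
Reagents that add atoms: none
Why: Nozaki–Hiyama–Kishi coupling, in which zerovalent nickel inserts into the alkenyl C–I bond far faster than into the hindered aryl C–Br bond and transmetalation gives a non-basic alkenyl species of trivalent chromium that adds 1,2 to the enolizable aldehyde with retention of the diene geometry; the new carbinol centre is racemic at this stage.

Step 7
Reactants: 14 rac-(3E,5E)-1-[2-bromo-3-(methoxymethoxy)phenyl]nonadeca-3,5-dien-2-ol
Product: 15 (3E,5E)-1-[2-bromo-3-(methoxymethoxy)phenyl]nonadeca-3,5-dien-2-one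
Conditions: Dess–Martin periodinane (1.3 equiv), NaHCO3, CH2Cl2, 0 °C → rt
Reagents that add atoms: none
Why: Dess–Martin oxidation converts the secondary dienylic alcohol into the ketone under buffered, non-acidic conditions that leave the diene, the acetal and the aryl bromide alone.

Step 8
Reactants: 15 (3E,5E)-1-[2-bromo-3-(methoxymethoxy)phenyl]nonadeca-3,5-dien-2-one
Product: 16 (2R,3E,5E)-1-[2-bromo-3-(methoxymethoxy)phenyl]nonadeca-3,5-dien-2-ol
Conditions: (S)-2-methyl-CBS-oxazaborolidine [(3aS)-1-methyl-3,3-diphenyltetrahydro-1H,3H-pyrrolo[1,2-c][1,3,2]oxazaborole] (0.2 equiv), catecholborane (1.8 equiv), toluene, −78 °C; then H2O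
Reagents that add atoms: none
Why: Corey–Bakshi–Shibata reduction, in which the (S)-oxazaborolidine binds catecholborane and the ketone so that the dienyl group lies away from the catalyst and hydride is delivered to the carbonyl face that gives the 2R alcohol, the catalyst alone setting this stereocentre, while at −78 °C 1,2-reduction should outrun conjugate reduction.

Step 9
Reactants: 16 (2R,3E,5E)-1-[2-bromo-3-(methoxymethoxy)phenyl]nonadeca-3,5-dien-2-ol; 17 methyl chloroformate
Product: 18 (2R,3E,5E)-1-[2-bromo-3-(methoxymethoxy)phenyl]nonadeca-3,5-dien-2-yl methyl carbonate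
Conditions: ClCO2Me (2 equiv), pyridine (3 equiv), 4-(dimethylamino)pyridine (cat.), CH2Cl2, 0 °C
Reagents that add atoms: methyl chloroformate 17, COC(=O)Cl
Why: Acylation of the secondary alcohol with the chloroformate under nucleophilic catalysis forms the carbonate without touching the C–O bond of the stereocentre, so the R configuration is retained.

Step 10
Reactants: 18 (2R,3E,5E)-1-[2-bromo-3-(methoxymethoxy)phenyl]nonadeca-3,5-dien-2-yl methyl carbonate
Product: 21 (3R)-3-[(1E,3E)-heptadeca-1,3-dienyl]-8-(methoxymethoxy)isochroman-1-one, via aryllithium 19 (not isolated), via tetrahedral lithium alkoxide 20 (not isolated)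
Conditions: n-BuLi (1.05 equiv), THF/Et2O/pentane (4:1:1), −100 °C → −78 °C; then AcOH, −78 °C → rt
Reagents that add atoms: none
Why: Parham cyclization (cycloacylation): at −100 °C n-BuLi exchanges the bromine at C8a faster than it adds to the weakly electrophilic carbonate or removes a benzylic or dienylic proton, and aryllithium 19, held by the neighbouring methoxymethoxy oxygen, attacks the carbonate carbonyl on the C3 oxygen to form the C8a–C1 bond. Ring B closes in a 6-exo-trig mode to the tetrahedral alkoxide 20, which loses methoxide to give the lactone; loss of the C3 alkoxide instead gives a methyl benzoate that relactonizes to the same product. The closest known reaction type is the intramolecular capture of aryllithiums from halogen–lithium exchange by esters, carbamates and carbonates to give benzo-fused lactones. No stereocentre is formed, and C3 keeps its R configuration because none of its bonds is broken and neither a transition metal nor an acid is present to ionize the dienylic C–O bond. The step needs site selectivity on ring A, secured by the position of the bromine, and chemoselectivity for exchange over carbonyl addition and carbonate elimination, secured by the low temperature, the single equivalent of n-BuLi and the cold acetic acid quench.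

Step 11
Reactants: 21 (3R)-3-[(1E,3E)-heptadeca-1,3-dienyl]-8-(methoxymethoxy)isochroman-1-one
Product: 22 (3R)-3-[(1E,3E)-heptadeca-1,3-dienyl]-8-hydroxyisochroman-1-one
Conditions: MgBr2·OEt2 (3 equiv), n-BuSH (3 equiv), Et2O, 0 °C → rt
Reagents that add atoms: none
Why: Chelation-assisted acetal cleavage, in which MgBr2 held between the lactone carbonyl and the peri acetal oxygen activates the methoxymethyl group and the thiol captures the methoxymethyl fragment, under aprotic, weakly Lewis acidic conditions that should not ionize the dienylic C3–O bond.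

**Compound list**
1 | tetradecanal | CCCCCCCCCCCCCC=O | starting material
2 | (triphenylphosphoranylidene)acetaldehyde | O=CC=P(c1ccccc1)(c1ccccc1)c1ccccc1 | starting material
3 | (E)-hexadec-2-enal | CCCCCCCCCCCCC/C=C/C=O | intermediate
4 | iodoform | IC(I)I | starting material
5 | (1E,3E)-1-iodoheptadeca-1,3-diene | CCCCCCCCCCCCC/C=C/C=C/I | intermediate
6 | 2-bromo-3-hydroxybenzaldehyde | O=Cc1cccc(O)c1Br | starting material
7 | chloromethyl methyl ether | COCCl | starting material
8 | 2-bromo-3-(methoxymethoxy)benzaldehyde | COCOc1cccc(C=O)c1Br | intermediate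
9 | (methoxymethyl)triphenylphosphonium chloride | [Cl-].COC[P+](c1ccccc1)(c1ccccc1)c1ccccc1 | starting material
10 | 2-bromo-1-(2-methoxyethenyl)-3-(methoxymethoxy)benzene, E/Z mixture | COC=Cc1cccc(OCOC)c1Br | intermediate
11 | 2-(acetoxymercurio)-2-[2-bromo-3-(methoxymethoxy)phenyl]acetaldehyde, racemic, not isolated | CC(=O)O[Hg]C(C=O)c1cccc(OCOC)c1Br | intermediate
12 | 2-[2-bromo-3-(methoxymethoxy)phenyl]acetaldehyde | O=CCc1cccc(OCOC)c1Br | intermediate
13 | (1E,3E)-heptadeca-1,3-dienylchromium dichloride, not isolated | CCCCCCCCCCCCC/C=C/C=C/[Cr](Cl)Cl | intermediate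
14 | rac-(3E,5E)-1-[2-bromo-3-(methoxymethoxy)phenyl]nonadeca-3,5-dien-2-ol | CCCCCCCCCCCCC/C=C/C=C/C(O)Cc1cccc(OCOC)c1Br | intermediate
15 | (3E,5E)-1-[2-bromo-3-(methoxymethoxy)phenyl]nonadeca-3,5-dien-2-one | CCCCCCCCCCCCC/C=C/C=C/C(=O)Cc1cccc(OCOC)c1Br | intermediate
16 | (2R,3E,5E)-1-[2-bromo-3-(methoxymethoxy)phenyl]nonadeca-3,5-dien-2-ol | CCCCCCCCCCCCC/C=C/C=C/[C@H](O)Cc1cccc(OCOC)c1Br | intermediate
17 | methyl chloroformate | COC(=O)Cl | starting material
18 | (2R,3E,5E)-1-[2-bromo-3-(methoxymethoxy)phenyl]nonadeca-3,5-dien-2-yl methyl carbonate | CCCCCCCCCCCCC/C=C/C=C/[C@H](OC(=O)OC)Cc1cccc(OCOC)c1Br | intermediate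
19 | (2R,3E,5E)-1-[2-lithio-3-(methoxymethoxy)phenyl]nonadeca-3,5-dien-2-yl methyl carbonate, not isolated | CCCCCCCCCCCCC/C=C/C=C/[C@H](OC(=O)OC)Cc1cccc(OCOC)c1[Li] | intermediate
20 | lithium (3R)-3-[(1E,3E)-heptadeca-1,3-dienyl]-1-methoxy-8-(methoxymethoxy)isochroman-1-olate, mixture at C1, not isolated | CCCCCCCCCCCCC/C=C/C=C/[C@H]1Cc2cccc(OCOC)c2C(O[Li])(OC)O1 | intermediate
21 | (3R)-3-[(1E,3E)-heptadeca-1,3-dienyl]-8-(methoxymethoxy)isochroman-1-one | CCCCCCCCCCCCC/C=C/C=C/[C@H]1Cc2cccc(OCOC)c2C(=O)O1 | intermediate
22 | (3R)-3-[(1E,3E)-heptadeca-1,3-dienyl]-8-hydroxyisochroman-1-one | CCCCCCCCCCCCC/C=C/C=C/[C@H]1Cc2cccc(O)c2C(=O)O1 | target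

**Step count and risks**

Total step count: 11. Longest linear sequence: 9 steps (steps 3 to 11, from 2-bromo-3-hydroxybenzaldehyde 6).

Steps most likely to fail:

Step 10 (key step). n-BuLi may add to the carbonate carbonyl or remove a benzylic or dienylic proton in competition with the exchange, the carbonate may then be eliminated to a conjugated triene, and the methoxide set free may reopen the lactone. The fallback sets out from alcohol 16 and separates metalation from acylation. Treatment with n-BuLi (2.2 equiv) in THF at −78 °C should first form the alkoxide and then exchange the bromine, giving lithium (2R,3E,5E)-1-[2-lithio-3-(methoxymethoxy)phenyl]nonadeca-3,5-dien-2-olate F1, a species with no internal electrophile. Carboxylation with CO2 and work-up at about pH 4 should give 2-[(2R,3E,5E)-2-hydroxynonadeca-3,5-dienyl]-6-(methoxymethoxy)benzoic acid F2. Lactonization with N-(3-dimethylaminopropyl)-N′-ethylcarbodiimide hydrochloride and 4-(dimethylamino)pyridine in CH2Cl2, if not already spontaneous, comes back to the route at lactone 21.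

Step 8. Facial discrimination in the hydride transfer may be weak because the arylmethyl and dienyl groups differ too little in effective size, which would give alcohol of low enantiomeric purity. The fallback sets out from racemic alcohol 14 and leaves out steps 7 and 8. Sharpless kinetic resolution with Ti(OiPr)4, L-(+)-diisopropyl tartrate and t-BuOOH (0.6 equiv) over 4 Å molecular sieves in CH2Cl2 at −20 °C should epoxidize the (S)-enantiomer at the C3–C4 alkene to (2S,3S,4S,5E)-1-[2-bromo-3-(methoxymethoxy)phenyl]-3,4-epoxynonadec-5-en-2-ol F3, which is discarded. The unreacted (R)-alcohol is the point at which the fallback comes back to the route, as compound 16; at most half of the material is kept.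

Step 5. Demercuration may be incomplete, and the arylacetaldehyde may undergo aldol self-condensation or air oxidation during its release and isolation. The fallback sets out from aldehyde 8 and reaches the same aldehyde by a final neutral oxidation. Methylenation with methyltriphenylphosphonium bromide and KOtBu in THF should give 2-bromo-1-ethenyl-3-(methoxymethoxy)benzene F4. Hydroboration with 9-borabicyclo[3.3.1]nonane in THF should give 9-{2-[2-bromo-3-(methoxymethoxy)phenyl]ethyl}-9-borabicyclo[3.3.1]nonane F5, and oxidation in the same flask with NaOH and H2O2 should give 2-[2-bromo-3-(methoxymethoxy)phenyl]ethanol F6. Dess–Martin oxidation of this alcohol comes back to the route at aldehyde 12, which is filtered and used directly in step 6.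

**Further compounds**
F1 | step 10 | lithium (2R,3E,5E)-1-[2-lithio-3-(methoxymethoxy)phenyl]nonadeca-3,5-dien-2-olate | CCCCCCCCCCCCC/C=C/C=C/[C@H](O[Li])Cc1cccc(OCOC)c1[Li]
F2 | step 10 | 2-[(2R,3E,5E)-2-hydroxynonadeca-3,5-dienyl]-6-(methoxymethoxy)benzoic acid | CCCCCCCCCCCCC/C=C/C=C/[C@H](O)Cc1cccc(OCOC)c1C(=O)O
F3 | step 8 | (2S,3S,4S,5E)-1-[2-bromo-3-(methoxymethoxy)phenyl]-3,4-epoxynonadec-5-en-2-ol | CCCCCCCCCCCCC/C=C/[C@@H]1O[C@H]1[C@@H](O)Cc1cccc(OCOC)c1Br
F4 | step 5 | 2-bromo-1-ethenyl-3-(methoxymethoxy)benzene | C=Cc1cccc(OCOC)c1Br
F5 | step 5 | 9-{2-[2-bromo-3-(methoxymethoxy)phenyl]ethyl}-9-borabicyclo[3.3.1]nonane | COCOc1cccc(CCB2C3CCCC2CCC3)c1Br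
F6 | step 5 | 2-[2-bromo-3-(methoxymethoxy)phenyl]ethanol | OCCc1cccc(OCOC)c1Br
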